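(The data are calculated with constants of no real substance, noise included.)

3 numbers are asked here: the bis adduct after 5.0 min in violet, blue and amber, where the two earlier runs reach half that time.

| flask | substrate | coupling partner | scavenger | remark | time |
|---|---|---|---|---|---|
| noon | 0.050 M | 0.045 M | 0.050 M | run made earlier |  |
| spring | 0.050 M | 0.088 M | 0.050 M | run made earlier |  |
| violet | 0.050 M | 0.0500 M | 0.0500 M |  | 5.0 min |
| blue | 0.050 M | 0.0750 M | 0.0500 M |  | 5.0 min |
| amber | 0.050 M | 0.100 M | 0.0500 M |  | 5.0 min |

| noon: time / min | noon: bis adduct / % | spring: time / min | spring: bis adduct / % |
|---|---|---|---|
| 0.667 | 2.3 | 0.200 | 0.3 |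
| 1.33 | 1.7 | 0.500 | 1.1 |
| 2.00 | 2.4 | 1.00 | 3.5 |
| 2.50 | 4.6 | 2.50 | 11.3 |

(readings scatter by 1 percentage point)

- a reading or a percentage of bis adduct counts all its forms, free or not

- amount of bis adduct at the end, in percent of the substrate charged, for each flask in turn (violet, blue, amber)

I compare the last readings of the earlier runs, 4.6% in noon and 11.3% in spring, both at 2.50 min, and read from them the partner order (the apparent reaction order), the power of the coupling partner charge that the bis adduct reading follows at a fixed time with the substrate and scavenger charges held as they stand in these runs: 1.34. This is a reading, and noon's figure carries an error of 1 percentage point. The spring run then rises from 3.5% at 1.00 min, and if I carry that straight line on to 5.0 min, it adds 13.0%, so the reading grows by a factor of 2.15 over that stretch. I assume the same factor for each new flask. Scaling noon's reading to the violet charge by the partner order and multiplying by this factor gives 11.4% for violet, and the partner order then gives 19.6% for blue and 28.8% for amber.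

The weak link is the single noon reading. I replace it by a straight rise from zero drawn across all of noon's readings, with its slope taken as their sum over the sum of their times, which gives 4.23% at 2.50 min and a partner order of 1.46. Violet then moves to 10.6% and amber to 29.3%, and I stay with my first row.

The forecast reads the spring run as “fast mono-addition followed by slow second addition” and gives 5.5%, 12% and 23%, which differs from my reckoning: it is lower in violet, in blue and in amber.

The flasks give 10.8%, 17.9% and 23.6%.

    substrate + coupling partner → first product + released group (k = 0.0390 M⁻¹ s⁻¹)
    coupling partner + first product → bis adduct + released group (k = 0.0780 M⁻¹ s⁻¹)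
    coupling partner + bis adduct → triple product + released group (k = 0.0140 M⁻¹ s⁻¹)
    coupling partner + triple product → tetra adduct + released group (k = 0.0250 M⁻¹ s⁻¹)
    crystals ⇌ released group, rate k5*(cs5 - [released group]) while solid is left; crystals form when [released group] > cs5 (solubility = 5.40 mM, k = 0.0820 s⁻¹)
    substrate + bis adduct ⇌ idle adduct A, settled at all times (K = 28.0 M⁻¹)
    substrate + released group ⇌ idle adduct B, settled at all times (K = 2200 M⁻¹)
    scavenger + released group → scavenged by-product (k = 2.80 M⁻¹ s⁻¹)

The partner order puts blue over violet at 1.72, and the flasks give 1.66; it puts amber over violet at 2.53, and the flasks give 2.19. In violet, first product is made 2.85 times faster than it is used up at 1.62 min, each step taken net, and 1.12 times faster at 5.00 min. At that end of the violet run first product stands at 17.8% of the substrate charged, with 59.4% of the coupling partner's own charge left.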